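The route rests on disconnecting the C8–C9 bond of ring B. The target shows a methine C8 (bearing C17) next to the quaternary C9 (bearing C20 and the C11 methylene), both beside the C1=C10 alkene: the imprint of a C8 radical adding to the β-carbon of a butenoate fixed on C10. A single iron-hydride-initiated 6-exo Giese cyclisation therefore forms C8–C9, closes ring B and sets both methyl-bearing centres. Its precursor is a ring A cyclohexene carrying the C4 quaternary centre (methyl, ester) from an asymmetric conjugate methylation, a but-3-enyl chain on C5 and an (E)-configured ethyl but-2-enoate arm on C10.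

Key step: step 8

Remark on the chemistry: halimane numbering is used (ring A = C1–C5 and C10; ring B = C5–C10; side chain C11–C16; C17 on C8; C18 = carboxyl carbon and C19 = methyl on C4; C20 on C9).
Remark on the chemistry: in step 1 the antipode of the chiral ligand that gives the S-configured C4 is assumed to be the one chosen.

Step 1
Reactants: 1 methyl 3-oxocyclohex-1-ene-1-carboxylate; 2 prop-2-en-1-yl acetate (allyl acetate)
Product: 4 methyl (1S,2R)-1-methyl-3-oxo-2-(prop-2-en-1-yl)cyclohexane-1-carboxylate (allyl cis to the ring methyl), via methylzinc enolate 3 (not isolated)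
Conditions: Me2Zn, Cu(OTf)2 (5 mol %), chiral sulfonate-bearing imidazolinium salt (5 mol %, N-heterocyclic carbene precursor), Et2O, −30 °C; then 2, Pd(PPh3)4 (3 mol %), THF, 0 °C; aq. NH4Cl
Reagents that add atoms: dimethylzinc, C[Zn]C
Why: Copper-catalysed asymmetric conjugate addition of the dialkylzinc to the β-ester cyclohexenone delivers methyl to the ester-bearing carbon β to the ketone under control of the chiral carbene ligand (C4, S), and the regiodefined zinc enolate then undergoes Tsuji–Trost allylation at C5 anti to the pseudoaxial C4 ester of the enolate half-chair, which should place the allyl group cis to the C4 methyl (C5, R).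

Step 2
Reactants: 4 methyl (1S,2R)-1-methyl-3-oxo-2-(prop-2-en-1-yl)cyclohexane-1-carboxylate
Product: 6 methyl (1S,2R)-1-methyl-2-(prop-2-en-1-yl)-3-[(trifluoromethanesulfonyl)oxy]cyclohex-3-ene-1-carboxylate, via potassium enolate 5 (not isolated)
Conditions: KN(SiMe3)2, THF, −78 °C; then PhNTf2, −78 → 0 °C; aq. NH4Cl
Reagents that add atoms: N-phenylbis(trifluoromethanesulfonimide), O=S(=O)(N(c1ccccc1)S(=O)(=O)C(F)(F)F)C(F)(F)F
Why: Kinetic enolisation by the hindered amide base removes a proton from the open C1 methylene and not the tertiary C5–H next to the quaternary centre, and O-sulfonylation of that enolate (enol triflate formation) fixes the C1=C10 alkene without touching C5.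

Step 3
Reactants: 7 ethyl but-2-ynoate
Product: 8 ethyl (2Z)-3-(4,4,5,5-tetramethyl-1,3,2-dioxaborolan-2-yl)but-2-enoate (boron trans to the ester)
Conditions: B2pin2, CuCl (3 mol %), NaOtBu (6 mol %), Xantphos (3 mol %), MeOH (2 equiv), THF, rt
Reagents that add atoms: bis(pinacolato)diboron, CC1(C)OB(OC1(C)C)B1OC(C)(C)C(C)(C)O1
Why: Copper-catalysed β-borylation of an ynoate (formal hydroboration) adds borylcopper syn across the alkyne with boron at the β-carbon and methanol protonates the α-carbon, so boron ends trans to the ester.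

Step 4
Reactants: 6 methyl (1S,2R)-1-methyl-2-(prop-2-en-1-yl)-3-[(trifluoromethanesulfonyl)oxy]cyclohex-3-ene-1-carboxylate; 8 ethyl (2Z)-3-(4,4,5,5-tetramethyl-1,3,2-dioxaborolan-2-yl)but-2-enoate
Product: 9 methyl (1S,2S)-3-[(2E)-4-ethoxy-4-oxobut-2-en-2-yl]-1-methyl-2-(prop-2-en-1-yl)cyclohex-3-ene-1-carboxylate
Conditions: Pd(dppf)Cl2 (5 mol %), K3PO4, 1,4-dioxane/H2O, 60 °C
Reagents that add atoms: none
Why: Suzuki–Miyaura coupling of an alkenyl triflate with an alkenylboronate proceeds with retention at both sp2 carbons, so the ring takes the place of boron trans to the ester and the (E)-dienoate results.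

Step 5
Reactants: 9 methyl (1S,2S)-3-[(2E)-4-ethoxy-4-oxobut-2-en-2-yl]-1-methyl-2-(prop-2-en-1-yl)cyclohex-3-ene-1-carboxylate
Product: 11 methyl (1S,2S)-3-[(2E)-4-ethoxy-4-oxobut-2-en-2-yl]-2-(3-hydroxypropyl)-1-methylcyclohex-3-ene-1-carboxylate, via alkylborane 10 (not isolated)
Conditions: 9-BBN, THF, 0 °C → rt; then 30% H2O2, aq. NaOAc, 0 °C → rt
Reagents that add atoms: hydrogen peroxide, OO
Why: Brown hydroboration with the bulky 9-BBN is selective for the monosubstituted terminal alkene over the trisubstituted ring alkene and the electron-poor enoate and places boron on the terminal carbon, and acetate-buffered peroxide oxidation spares both esters.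

Step 6
Reactants: 11 methyl (1S,2S)-3-[(2E)-4-ethoxy-4-oxobut-2-en-2-yl]-2-(3-hydroxypropyl)-1-methylcyclohex-3-ene-1-carboxylate
Product: 12 methyl (1S,2S)-3-[(2E)-4-ethoxy-4-oxobut-2-en-2-yl]-1-methyl-2-(3-oxopropyl)cyclohex-3-ene-1-carboxylate
Conditions: DMP, CH2Cl2, rt
Reagents that add atoms: none
Why: Dess–Martin oxidation converts the primary alcohol into the aldehyde under neutral conditions that leave the dienoate, the ester and the C5 centre untouched.

Step 7
Reactants: 12 methyl (1S,2S)-3-[(2E)-4-ethoxy-4-oxobut-2-en-2-yl]-1-methyl-2-(3-oxopropyl)cyclohex-3-ene-1-carboxylate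
Product: 13 methyl (1S,2S)-2-(but-3-en-1-yl)-3-[(2E)-4-ethoxy-4-oxobut-2-en-2-yl]-1-methylcyclohex-3-ene-1-carboxylate
Conditions: Ph3PCH3Br, KN(SiMe3)2, THF, 0 °C; then 12, −78 → 0 °C
Reagents that add atoms: methyltriphenylphosphonium bromide, C[P+](c1ccccc1)(c1ccccc1)c1ccccc1.[Br-]
Why: Wittig methylenation with the non-stabilised ylide is selective for the aldehyde over the two esters and the hindered β,β-disubstituted enoate and installs the terminal C8=C17 alkene.

Step 8
Reactants: 13 methyl (1S,2S)-2-(but-3-en-1-yl)-3-[(2E)-4-ethoxy-4-oxobut-2-en-2-yl]-1-methylcyclohex-3-ene-1-carboxylate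
Product: 14 methyl (1S,5S,6R,8aS)-5-(2-ethoxy-2-oxoethyl)-1,5,6-trimethyl-1,2,3,5,6,7,8,8a-octahydronaphthalene-1-carboxylate
Conditions: Fe(acac)3 (0.5 equiv), PhSiH3 (2.5 equiv, added slowly), EtOH/ethylene glycol, 0.02 M, 60 °C
Reagents that add atoms: none
Why: Fe(acac)3 and PhSiH3 in ethanol form an iron hydride that transfers a hydrogen atom to the terminal C17 of the only unactivated alkene, the secondary C8 radical adds to C9 (the β-carbon of the dienoate), and the ester-stabilised C11 radical is reduced by divalent iron and protonated by the solvent. This is a metal-hydride hydrogen-atom-transfer Giese cyclisation, the intramolecular form of the reductive olefin–acrylate coupling that is established for building quaternary carbons. Ring B closes 6-exo-trig through a chair in which H5 is axial, because ring A holds C4 near the plane of the C1=C10 alkene. C9 is controlled by the rotamer about C9–C10: the s-trans dienoate, which keeps C20 away from the C5–C6 bond, turns C11 toward C5, so attack from the face of the tether should make C11 axial and cis to H5 and leave C20 equatorial (9S). C8 is controlled by the orientation of the radical in that chair: placing C17 anti to the C11 ester arm and gauche only to C20 should give the 8R centre with C17 trans to C11, the less secure of the two selectivities. The step also needs closure at C9 instead of 5-exo attack at C10 or bridged 6-endo attack at C1, and cyclisation must outrun a second hydrogen-atom transfer; the polarity match of the alkyl radical with the β-position, the strain of the bridged alternative, high dilution and slow silane addition are relied on for this.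

Step 9
Reactants: 14 methyl (1S,5S,6R,8aS)-5-(2-ethoxy-2-oxoethyl)-1,5,6-trimethyl-1,2,3,5,6,7,8,8a-octahydronaphthalene-1-carboxylate
Product: 15 methyl (1S,5S,6R,8aS)-5-(2-hydroxyethyl)-1,5,6-trimethyl-1,2,3,5,6,7,8,8a-octahydronaphthalene-1-carboxylate
Conditions: LiBH4, THF, 0 °C → rt
Reagents that add atoms: none
Why: Borohydride ester reduction discriminates by hindrance: the C12 ethyl ester on a methylene is reduced to the primary alcohol while the C18 methyl ester on the quaternary C4 is shielded.

Step 10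
Reactants: 15 methyl (1S,5S,6R,8aS)-5-(2-hydroxyethyl)-1,5,6-trimethyl-1,2,3,5,6,7,8,8a-octahydronaphthalene-1-carboxylate
Product: 16 methyl (1S,5S,6R,8aS)-5-(2-iodoethyl)-1,5,6-trimethyl-1,2,3,5,6,7,8,8a-octahydronaphthalene-1-carboxylate
Conditions: I2, PPh3, imidazole, CH2Cl2, 0 °C → rt
Reagents that add atoms: iodine, II
Why: Appel-type iodination activates the primary alcohol as an oxyphosphonium ion that iodide displaces by SN2 at the unhindered C12.

Step 11
Reactants: 17 ethyl 3-oxobutanoate (ethyl acetoacetate)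
Product: 18 ethyl (2E)-3-[(trifluoromethanesulfonyl)oxy]but-2-enoate (triflate trans to the ester)
Conditions: Tf2O, aq. Me4NOH, hexane, 5 °C
Reagents that add atoms: trifluoromethanesulfonic anhydride, O=S(=O)(OS(=O)(=O)C(F)(F)F)C(F)(F)F
Why: O-Sulfonylation of the β-keto ester enolate with a non-coordinating ammonium counter-ion traps the open, non-chelated enolate, in which the enolate oxygen lies anti to the ester, and so should give the (E)-enol triflate.

Step 12
Reactants: 16 methyl (1S,5S,6R,8aS)-5-(2-iodoethyl)-1,5,6-trimethyl-1,2,3,5,6,7,8,8a-octahydronaphthalene-1-carboxylate; 18 ethyl (2E)-3-[(trifluoromethanesulfonyl)oxy]but-2-enoate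
Product: 20 methyl (1S,5S,6R,8aS)-5-[(3E)-5-ethoxy-3-methyl-5-oxopent-3-en-1-yl]-1,5,6-trimethyl-1,2,3,5,6,7,8,8a-octahydronaphthalene-1-carboxylate, via alkylzinc iodide 19 (not isolated)
Conditions: Zn dust, LiCl, THF, 40 °C; then 18, Pd(PPh3)4 (5 mol %), rt
Reagents that add atoms: none
Why: Direct zinc insertion into the primary iodide tolerates the ester, and the Negishi coupling of the alkylzinc with the alkenyl triflate proceeds with retention, so the C12 chain ends trans to the ester and the 13E alkene is set.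

Step 13
Reactants: 20 methyl (1S,5S,6R,8aS)-5-[(3E)-5-ethoxy-3-methyl-5-oxopent-3-en-1-yl]-1,5,6-trimethyl-1,2,3,5,6,7,8,8a-octahydronaphthalene-1-carboxylate
Product: 21 methyl (1S,5S,6R,8aS)-5-[(3E)-5-hydroxy-3-methylpent-3-en-1-yl]-1,5,6-trimethyl-1,2,3,5,6,7,8,8a-octahydronaphthalene-1-carboxylate
Conditions: i-Bu2AlH, CH2Cl2, −78 °C; aq. potassium sodium tartrate
Reagents that add atoms: none
Why: Aluminium hydride 1,2-reduction of the conjugated ethyl ester at low temperature gives the allylic alcohol without touching the alkene geometry, and the C18 ester on the quaternary carbon is too hindered to react.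

Step 14
Reactants: 21 methyl (1S,5S,6R,8aS)-5-[(3E)-5-hydroxy-3-methylpent-3-en-1-yl]-1,5,6-trimethyl-1,2,3,5,6,7,8,8a-octahydronaphthalene-1-carboxylate
Product: 22 (1S,5S,6R,8aS)-5-[(3E)-5-hydroxy-3-methylpent-3-en-1-yl]-1,5,6-trimethyl-1,2,3,5,6,7,8,8a-octahydronaphthalene-1-carboxylic acid
Conditions: NaSEt, DMF, 90 °C; then aq. HCl to pH 3
Reagents that add atoms: none
Why: Thiolate dealkylation of the methyl ester by SN2 attack at the O-methyl carbon bypasses the hindered carbonyl of the quaternary C18 ester and leaves the alkenes and the allylic alcohol untouched.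

Step 15
Reactants: 22 (1S,5S,6R,8aS)-5-[(3E)-5-hydroxy-3-methylpent-3-en-1-yl]-1,5,6-trimethyl-1,2,3,5,6,7,8,8a-octahydronaphthalene-1-carboxylic acid
Product: 23 (1S,5S,6R,8aS)-1,5,6-trimethyl-5-[(3E)-3-methyl-5-(propanoyloxy)pent-3-en-1-yl]-1,2,3,5,6,7,8,8a-octahydronaphthalene-1-carboxylic acid (CNP0223570.1)
Conditions: (EtCO)2O, pyridine, DMAP (cat.), CH2Cl2, 0 °C → rt; then aq. NaHCO3/THF
Reagents that add atoms: propanoic anhydride, CCC(=O)OC(=O)CC
Why: DMAP-catalysed acylation esterifies the primary allylic alcohol, whereas the hindered tertiary carboxylic acid cannot be esterified by the anhydride and any mixed anhydride formed at C18 is hydrolysed at the propanoyl carbonyl during the bicarbonate work-up.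

Compound list
1 | methyl 3-oxocyclohex-1-ene-1-carboxylate | COC(=O)C1=CC(=O)CCC1 | starting material
2 | prop-2-en-1-yl acetate (allyl acetate) | CC(=O)OCC=C | starting material
3 | methyl[(3S)-3-(methoxycarbonyl)-3-methylcyclohex-1-en-1-olato]zinc (methylzinc enolate, C5=C10) | C[Zn]OC1=C[C@@](C)(C(=O)OC)CCC1 | intermediate
4 | methyl (1S,2R)-1-methyl-3-oxo-2-(prop-2-en-1-yl)cyclohexane-1-carboxylate | O=C1CCC[C@](C)(C(=O)OC)[C@H]1CC=C | intermediate
5 | potassium (5S,6R)-5-(methoxycarbonyl)-5-methyl-6-(prop-2-en-1-yl)cyclohex-1-en-1-olate | [K+].[O-]C1=CCC[C@](C)(C(=O)OC)[C@H]1CC=C | intermediate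
6 | methyl (1S,2R)-1-methyl-2-(prop-2-en-1-yl)-3-[(trifluoromethanesulfonyl)oxy]cyclohex-3-ene-1-carboxylate | O=S(=O)(OC1=CCC[C@](C)(C(=O)OC)[C@H]1CC=C)C(F)(F)F | intermediate
7 | ethyl but-2-ynoate | CC#CC(=O)OCC | starting material
8 | ethyl (2Z)-3-(4,4,5,5-tetramethyl-1,3,2-dioxaborolan-2-yl)but-2-enoate | CCOC(=O)/C=C(\C)B1OC(C)(C)C(C)(C)O1 | intermediate
9 | methyl (1S,2S)-3-[(2E)-4-ethoxy-4-oxobut-2-en-2-yl]-1-methyl-2-(prop-2-en-1-yl)cyclohex-3-ene-1-carboxylate | CCOC(=O)/C=C(\C)C1=CCC[C@](C)(C(=O)OC)[C@H]1CC=C | intermediate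
10 | methyl (1S,2S)-2-[3-(9-borabicyclo[3.3.1]nonan-9-yl)propyl]-3-[(2E)-4-ethoxy-4-oxobut-2-en-2-yl]-1-methylcyclohex-3-ene-1-carboxylate | CCOC(=O)/C=C(\C)C1=CCC[C@](C)(C(=O)OC)[C@H]1CCCB1C2CCCC1CCC2 | intermediate
11 | methyl (1S,2S)-3-[(2E)-4-ethoxy-4-oxobut-2-en-2-yl]-2-(3-hydroxypropyl)-1-methylcyclohex-3-ene-1-carboxylate | CCOC(=O)/C=C(\C)C1=CCC[C@](C)(C(=O)OC)[C@H]1CCCO | intermediate
12 | methyl (1S,2S)-3-[(2E)-4-ethoxy-4-oxobut-2-en-2-yl]-1-methyl-2-(3-oxopropyl)cyclohex-3-ene-1-carboxylate | CCOC(=O)/C=C(\C)C1=CCC[C@](C)(C(=O)OC)[C@H]1CCC=O | intermediate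
13 | methyl (1S,2S)-2-(but-3-en-1-yl)-3-[(2E)-4-ethoxy-4-oxobut-2-en-2-yl]-1-methylcyclohex-3-ene-1-carboxylate | CCOC(=O)/C=C(\C)C1=CCC[C@](C)(C(=O)OC)[C@H]1CCC=C | intermediate
14 | methyl (1S,5S,6R,8aS)-5-(2-ethoxy-2-oxoethyl)-1,5,6-trimethyl-1,2,3,5,6,7,8,8a-octahydronaphthalene-1-carboxylate | CCOC(=O)C[C@]1(C)C2=CCC[C@](C)(C(=O)OC)[C@H]2CC[C@H]1C | intermediate
15 | methyl (1S,5S,6R,8aS)-5-(2-hydroxyethyl)-1,5,6-trimethyl-1,2,3,5,6,7,8,8a-octahydronaphthalene-1-carboxylate | OCC[C@]1(C)C2=CCC[C@](C)(C(=O)OC)[C@H]2CC[C@H]1C | intermediate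
16 | methyl (1S,5S,6R,8aS)-5-(2-iodoethyl)-1,5,6-trimethyl-1,2,3,5,6,7,8,8a-octahydronaphthalene-1-carboxylate | ICC[C@]1(C)C2=CCC[C@](C)(C(=O)OC)[C@H]2CC[C@H]1C | intermediate
17 | ethyl 3-oxobutanoate (ethyl acetoacetate) | CCOC(=O)CC(C)=O | starting material
18 | ethyl (2E)-3-[(trifluoromethanesulfonyl)oxy]but-2-enoate | CCOC(=O)/C=C(\C)OS(=O)(=O)C(F)(F)F | intermediate
19 | C12 alkylzinc iodide of 16 (iodine of 16 replaced by ZnI, all stereocentres as in 16) | I[Zn]CC[C@]1(C)C2=CCC[C@](C)(C(=O)OC)[C@H]2CC[C@H]1C | intermediate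
20 | methyl (1S,5S,6R,8aS)-5-[(3E)-5-ethoxy-3-methyl-5-oxopent-3-en-1-yl]-1,5,6-trimethyl-1,2,3,5,6,7,8,8a-octahydronaphthalene-1-carboxylate | CCOC(=O)/C=C(\C)CC[C@]1(C)C2=CCC[C@](C)(C(=O)OC)[C@H]2CC[C@H]1C | intermediate
21 | methyl (1S,5S,6R,8aS)-5-[(3E)-5-hydroxy-3-methylpent-3-en-1-yl]-1,5,6-trimethyl-1,2,3,5,6,7,8,8a-octahydronaphthalene-1-carboxylate | OC/C=C(\C)CC[C@]1(C)C2=CCC[C@](C)(C(=O)OC)[C@H]2CC[C@H]1C | intermediate
22 | (1S,5S,6R,8aS)-5-[(3E)-5-hydroxy-3-methylpent-3-en-1-yl]-1,5,6-trimethyl-1,2,3,5,6,7,8,8a-octahydronaphthalene-1-carboxylic acid | OC/C=C(\C)CC[C@]1(C)C2=CCC[C@](C)(C(=O)O)[C@H]2CC[C@H]1C | intermediate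
23 | (1S,5S,6R,8aS)-1,5,6-trimethyl-5-[(3E)-3-methyl-5-(propanoyloxy)pent-3-en-1-yl]-1,2,3,5,6,7,8,8a-octahydronaphthalene-1-carboxylic acid | CCC(=O)OC/C=C(\C)CC[C@]1(C)C2=CCC[C@](C)(C(=O)O)[C@H]2CC[C@H]1C | target

Total step count: 15.
Longest linear sequence: 13 steps (steps 1, 2, 4–10 and 12–15; steps 3 and 11 prepare the two coupling partners 8 and 18).

Steps most likely to fail

Step 8. The secondary C8 radical may be quenched by a second hydrogen-atom transfer, or may return an isomerised alkene, before it attacks the hindered C9. The facial selectivity at C8 may also be low, and prolonged exposure could start hydrogen-atom transfer to the C1=C10 alkene of the product. The fallback sets out from aldehyde 12 and comes back to the route at 14. Ohira–Bestmann homologation (dimethyl (1-diazo-2-oxopropyl)phosphonate, K2CO3, EtOH) would give the but-3-ynyl dienoate F1. Bu3SnH with AIBN in hot benzene adds a stannyl radical to the alkyne terminus, and the much more reactive alkenyl radical at C8 closes 6-exo on C9 (stannyl-radical enyne cyclisation) to give the (tributylstannyl)methylidene bicycle F2. Protodestannylation with HCl gives the C8 methylidene diester F3. Carbonyl-directed hydrogenation with [Ir(cod)(PCy3)(py)]PF6 and H2 then lets the C12 ester on the axial C11 arm deliver hydrogen to the face of C8 cis to C11, which should give 14 with C17 trans to C11.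

Step 1. The allylation of the zinc enolate may show poor facial selectivity, because the methyl and ester groups on C4 differ little in size; proton exchange between enolates could also move the allyl group to C1 or erode C5. The fallback sets out from 1 and comes back at 4. After the same conjugate methylation the enolate is acylated on oxygen with allyl chloroformate to give the allyl enol carbonate F4. Decarboxylative asymmetric allylation with Pd2(dba)3 and a chiral bis(2-diphenylphosphinobenzoyl)-1,2-diaminocyclohexane ligand regenerates the enolate as an ion pair with the allylpalladium cation and sets C5 under catalyst control instead of substrate control.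

Step 12. Zinc insertion may be sluggish, the alkylpalladium intermediate may undergo β-hydride elimination, or the E geometry may be lost through isomerisation of the β-acyl alkenylpalladium species. The fallback sets out from iodide 16 and comes back at 20. Displacement of iodide with lithium acetylide–ethylenediamine complex in DMSO gives the terminal alkyne F5. Methylalumination with AlMe3 catalysed by Cp2ZrCl2 adds methyl and aluminium syn, with aluminium on the terminal carbon, and trapping the alkenylalane with ethyl chloroformate gives 20 with the E geometry fixed by the syn addition.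

Further compounds
F1 | step 8 | methyl (1S,2S)-2-(but-3-yn-1-yl)-3-[(2E)-4-ethoxy-4-oxobut-2-en-2-yl]-1-methylcyclohex-3-ene-1-carboxylate | CCOC(=O)/C=C(\C)C1=CCC[C@](C)(C(=O)OC)[C@H]1CCC#C
F2 | step 8 | methyl (1S,5R,8aS)-5-(2-ethoxy-2-oxoethyl)-1,5-dimethyl-6-[(tributylstannyl)methylidene]-1,2,3,5,6,7,8,8a-octahydronaphthalene-1-carboxylate (alkene geometry not controlled) | CCOC(=O)C[C@]1(C)C2=CCC[C@](C)(C(=O)OC)[C@H]2CCC1=C[Sn](CCCC)(CCCC)CCCC
F3 | step 8 | methyl (1S,5S,8aS)-5-(2-ethoxy-2-oxoethyl)-1,5-dimethyl-6-methylidene-1,2,3,5,6,7,8,8a-octahydronaphthalene-1-carboxylate | CCOC(=O)C[C@]1(C)C2=CCC[C@](C)(C(=O)OC)[C@H]2CCC1=C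
F4 | step 1 | methyl (1S)-1-methyl-3-{[(prop-2-en-1-yloxy)carbonyl]oxy}cyclohex-2-ene-1-carboxylate | C=CCOC(=O)OC1=C[C@@](C)(C(=O)OC)CCC1
F5 | step 12 | methyl (1S,5S,6R,8aS)-5-(but-3-yn-1-yl)-1,5,6-trimethyl-1,2,3,5,6,7,8,8a-octahydronaphthalene-1-carboxylate | C#CCC[C@]1(C)C2=CCC[C@](C)(C(=O)OC)[C@H]2CC[C@H]1C
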